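**Retrosynthetic overview**
1. Integracin D ⇐ hydrogenolysis of three benzyl ethers ⇐ sulfation of the single free phenol of 19.
2. 19 ⇐ B-alkyl Suzuki coupling of the terminal alkene of ester 15 with 3-(benzyloxy)-5-bromophenol 17.
3. 15 ⇐ acyl chloride esterification of benzoic acid 13 with alkenol 7; 13 ⇐ Pinnick oxidation and B-alkyl Suzuki coupling of acetate 8 with bromoaldehyde 10.
4. Both stereocentres come from one building block, (S)-undec-10-en-4-ol 7, made by forming C3–C4: a sparteine-lithiated oct-7-enyl carbamate (α-oxy carbanion, reversed polarity at the carbinol carbon) is joined to n-propyl-Bpin by 1,2-metallate shift, then oxidised.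
5. No ring is formed; both benzene rings are bought (9 and 16).

Assumption: the target is the free aryl hydrogen sulfate as drawn; it is carried as its sodium salt, protonated in the last operation, and best stored as the salt.

**Route**

Step 1
Reactants: 1 oct-7-en-1-ol
Product: 2 oct-7-en-1-yl N,N-diisopropylcarbamate
Conditions: iPr2NCOCl (1.2 equiv), Et3N (1.5 equiv), CH2Cl2, reflux, 24 h
Reagents that add atoms: N,N-diisopropylcarbamoyl chloride, CC(C)N(C(C)C)C(Cl)=O
Why: Carbamoylation of a primary alcohol (nucleophilic acyl substitution) installs the directing and leaving group needed for Hoppe lithiation; no stereocentre is involved.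

Step 2
Reactants: 2 oct-7-en-1-yl N,N-diisopropylcarbamate; 3 4,4,5,5-tetramethyl-2-propyl-1,3,2-dioxaborolane
Product: 7 (S)-undec-10-en-4-ol, via lithiated carbamate 4 (not isolated), via boronate complex 5 (not isolated), via secondary boronic ester 6 (not isolated)
Conditions: s-BuLi (1.3 equiv), (−)-sparteine (1.3 equiv), Et2O, −78 °C, 5 h; 3 (1.5 equiv), −78 °C, 1 h; MgBr2·OEt2 (2 equiv), reflux, 16 h; then NaOH (2 M aq), H2O2 (30%), THF, 0 °C to rt
Reagents that add atoms: hydrogen peroxide, OO
Why: Hoppe asymmetric deprotonation followed by Aggarwal lithiation–borylation (a Matteson-type 1,2-metallate rearrangement): s-BuLi/(−)-sparteine removes the pro-S hydrogen next to oxygen, so C4 (normally an electrophilic carbonyl-type carbon) becomes the configurationally stable α-oxy carbanion 4, which adds to the boron of 3 with retention, the propyl group then shifts from boron to carbon with inversion as the carbamate leaves, and stereoretentive C–B oxidation gives the (S) alcohol (typically about 97:3 er).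

Step 3
Reactants: 7 (S)-undec-10-en-4-ol
Product: 8 (S)-undec-10-en-4-yl acetate
Conditions: Ac2O, pyridine, DMAP (cat.), CH2Cl2, rt
Reagents that add atoms: acetic anhydride, CC(=O)OC(C)=O
Why: DMAP-catalysed acylation of the secondary alcohol; the C–O bond at the stereocentre is untouched, so (S) is retained.

Step 4
Reactants: 9 1,3-bis(benzyloxy)-5-bromobenzene
Product: 10 2,4-bis(benzyloxy)-6-bromobenzaldehyde
Conditions: POCl3 (1.5 equiv), DMF, 0 °C to 90 °C; then H2O (ice), rt
Reagents that add atoms: N,N-dimethylformamide, CN(C)C=O; water, O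
Why: Vilsmeier–Haack formylation (electrophilic aromatic substitution) goes to the carbon para to one benzyloxy group and ortho to the other, the position between the two ethers being more hindered, as is known for 1-bromo-3,5-dimethoxybenzene.

Step 5
Reactants: 8 (S)-undec-10-en-4-yl acetate; 10 2,4-bis(benzyloxy)-6-bromobenzaldehyde
Product: 12 (S)-11-[3,5-bis(benzyloxy)-2-formylphenyl]undecan-4-yl acetate, via B-alkyl-9-BBN adduct 11 (not isolated)
Conditions: (9-BBN)2 (0.5 equiv per 1.05 equiv 8), THF, 0 °C to rt, 4 h; then K3PO4 (3 M aq, 3 equiv); 10 (0.9 equiv), PdCl2(dppf) (5 mol %), DMF, 50 °C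
Reagents that add atoms: none
Why: Anti-Markovnikov hydroboration of the terminal alkene followed by B-alkyl Suzuki–Miyaura coupling with the formyl-activated aryl bromide; forming the hydroxyborate with aqueous base before 10 is added prevents aldehyde reduction, and the acetate and the remote stereocentre are unaffected.

Step 6
Reactants: 12 (S)-11-[3,5-bis(benzyloxy)-2-formylphenyl]undecan-4-yl acetate
Product: 13 2-[(S)-8-acetoxyundecyl]-4,6-bis(benzyloxy)benzoic acid
Conditions: NaClO2 (3 equiv), NaH2PO4 (3 equiv), 2-methyl-2-butene (10 equiv), t-BuOH/THF/H2O, 0 °C to rt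
Reagents that add atoms: sodium chlorite, [Na+].[O-]Cl=O
Why: Pinnick oxidation converts the hindered aryl aldehyde to the acid under buffered conditions, with 2-methyl-2-butene trapping HOCl so that the electron-rich ring is not chlorinated and the acetate and benzyl ethers survive.

Step 7
Reactants: 13 2-[(S)-8-acetoxyundecyl]-4,6-bis(benzyloxy)benzoic acid; 7 (S)-undec-10-en-4-ol
Product: 15 (S)-undec-10-en-4-yl 2-[(S)-8-acetoxyundecyl]-4,6-bis(benzyloxy)benzoate, via acid chloride 14 (not isolated)
Conditions: (COCl)2 (1.5 equiv), DMF (cat.), CH2Cl2, 0 °C to rt, evaporate; then 7 (1.2 equiv), Et3N (3 equiv), DMAP (1 equiv), CH2Cl2, 0 °C to 40 °C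
Reagents that add atoms: none
Why: Acyl chloride formation and DMAP-mediated acylation of the secondary alcohol, where the electron-rich aroyl chloride readily forms an acylpyridinium species despite its two ortho substituents; acylation occurs at oxygen, so the (S) carbinol centre is retained.

Step 8
Reactants: 16 5-bromobenzene-1,3-diol
Product: 17 3-(benzyloxy)-5-bromophenol
Conditions: BnBr (1.0 equiv), K2CO3 (1.1 equiv), acetone, reflux
Reagents that add atoms: benzyl bromide, BrCc1ccccc1
Why: Williamson ether synthesis with one equivalent of benzyl bromide gives the mono-ether statistically (about 45%), the recovered diol being recycled and the bis-ether by-product being compound 9.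

Step 9
Reactants: 15 (S)-undec-10-en-4-yl 2-[(S)-8-acetoxyundecyl]-4,6-bis(benzyloxy)benzoate; 17 3-(benzyloxy)-5-bromophenol
Product: 19 (S)-11-[3-(benzyloxy)-5-hydroxyphenyl]undecan-4-yl 2-[(S)-8-acetoxyundecyl]-4,6-bis(benzyloxy)benzoate, via B-alkyl-9-BBN adduct 18 (not isolated)
Conditions: (9-BBN)2 (0.6 equiv), THF, rt, 4 h; then 17 (1.2 equiv), Pd(OAc)2 (5 mol %), SPhos (10 mol %), K3PO4 (aq, 4 equiv), THF/H2O, 45 °C
Reagents that add atoms: none
Why: Chemoselective 9-BBN hydroboration of the terminal alkene (esters untouched) and B-alkyl Suzuki–Miyaura coupling, the electron-rich SPhos-ligated palladium catalyst being chosen because the bromophenol reacts as its phenoxide; no stereocentre is touched.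

Step 10
Reactants: 19 (S)-11-[3-(benzyloxy)-5-hydroxyphenyl]undecan-4-yl 2-[(S)-8-acetoxyundecyl]-4,6-bis(benzyloxy)benzoate
Product: 20 sodium 3-(benzyloxy)-5-[(S)-8-({2-[(S)-8-acetoxyundecyl]-4,6-bis(benzyloxy)benzoyl}oxy)undecyl]phenyl sulfate
Conditions: SO3·pyridine (4 equiv), pyridine, 40 °C; then NaHCO3 (aq); Sephadex LH-20 (MeOH)
Reagents that add atoms: sulfur trioxide–pyridine complex, O=S(=O)([O-])[n+]1ccccc1; sodium hydrogen carbonate, OC(=O)[O-].[Na+]
Why: O-Sulfonation of the only free hydroxyl group (the lower-ring phenol) with the SO3–pyridine complex, followed by exchange to the sodium salt so that no pyridine remains to poison the hydrogenolysis catalyst.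

Step 11
Reactants: 20 sodium 3-(benzyloxy)-5-[(S)-8-({2-[(S)-8-acetoxyundecyl]-4,6-bis(benzyloxy)benzoyl}oxy)undecyl]phenyl sulfate
Product: 21 Integracin D
Conditions: H2 (1 atm), 10% Pd/C, MeOH/EtOAc, rt; then HCl (0.1 M aq, 1.0 equiv), 0 °C, n-BuOH extraction
Reagents that add atoms: none
Why: Catalytic hydrogenolysis removes the three aryl benzyl ethers while the aryl sulfate, the acetate, the benzoate and both stereocentres are untouched, and stoichiometric acid then protonates the sulfate.

**Compound list**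
1 | oct-7-en-1-ol | C=CCCCCCCO | starting material
2 | oct-7-en-1-yl N,N-diisopropylcarbamate | C=CCCCCCCOC(=O)N(C(C)C)C(C)C | intermediate
3 | 4,4,5,5-tetramethyl-2-propyl-1,3,2-dioxaborolane (n-propylboronic acid pinacol ester) | CCCB1OC(C)(C)C(C)(C)O1 | starting material
4 | (S)-1-lithiooct-7-en-1-yl N,N-diisopropylcarbamate, (−)-sparteine complex (ligand not drawn) | [Li][C@@H](CCCCCC=C)OC(=O)N(C(C)C)C(C)C | intermediate
5 | lithium (S)-boronate complex formed from 4 and 3 | CCC[B-]1(OC(C)(C)C(C)(C)O1)[C@@H](CCCCCC=C)OC(=O)N(C(C)C)C(C)C.[Li+] | intermediate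
6 | (S)-4,4,5,5-tetramethyl-2-(undec-10-en-4-yl)-1,3,2-dioxaborolane | CCC[C@@H](CCCCCC=C)B1OC(C)(C)C(C)(C)O1 | intermediate
7 | (S)-undec-10-en-4-ol | CCC[C@@H](CCCCCC=C)O | intermediate
8 | (S)-undec-10-en-4-yl acetate | CCC[C@@H](CCCCCC=C)OC(C)=O | intermediate
9 | 1,3-bis(benzyloxy)-5-bromobenzene | Brc1cc(OCc2ccccc2)cc(OCc2ccccc2)c1 | starting material
10 | 2,4-bis(benzyloxy)-6-bromobenzaldehyde | O=Cc1c(Br)cc(OCc2ccccc2)cc1OCc1ccccc1 | intermediate
11 | (S)-11-(9-borabicyclo[3.3.1]nonan-9-yl)undecan-4-yl acetate | CCC[C@@H](CCCCCCCB1C2CCCC1CCC2)OC(C)=O | intermediate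
12 | (S)-11-[3,5-bis(benzyloxy)-2-formylphenyl]undecan-4-yl acetate | CCC[C@@H](CCCCCCCc1cc(OCc2ccccc2)cc(OCc2ccccc2)c1C=O)OC(C)=O | intermediate
13 | 2-[(S)-8-acetoxyundecyl]-4,6-bis(benzyloxy)benzoic acid | CCC[C@@H](CCCCCCCc1cc(OCc2ccccc2)cc(OCc2ccccc2)c1C(=O)O)OC(C)=O | intermediate
14 | 2-[(S)-8-acetoxyundecyl]-4,6-bis(benzyloxy)benzoyl chloride | CCC[C@@H](CCCCCCCc1cc(OCc2ccccc2)cc(OCc2ccccc2)c1C(=O)Cl)OC(C)=O | intermediate
15 | (S)-undec-10-en-4-yl 2-[(S)-8-acetoxyundecyl]-4,6-bis(benzyloxy)benzoate | CCC[C@@H](CCCCCCCc1cc(OCc2ccccc2)cc(OCc2ccccc2)c1C(=O)O[C@@H](CCC)CCCCCC=C)OC(C)=O | intermediate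
16 | 5-bromobenzene-1,3-diol | Oc1cc(O)cc(Br)c1 | starting material
17 | 3-(benzyloxy)-5-bromophenol | Oc1cc(Br)cc(OCc2ccccc2)c1 | intermediate
18 | (S)-11-(9-borabicyclo[3.3.1]nonan-9-yl)undecan-4-yl 2-[(S)-8-acetoxyundecyl]-4,6-bis(benzyloxy)benzoate | CCC[C@@H](CCCCCCCc1cc(OCc2ccccc2)cc(OCc2ccccc2)c1C(=O)O[C@@H](CCC)CCCCCCCB1C2CCCC1CCC2)OC(C)=O | intermediate
19 | (S)-11-[3-(benzyloxy)-5-hydroxyphenyl]undecan-4-yl 2-[(S)-8-acetoxyundecyl]-4,6-bis(benzyloxy)benzoate | CCC[C@@H](CCCCCCCc1cc(OCc2ccccc2)cc(OCc2ccccc2)c1C(=O)O[C@@H](CCC)CCCCCCCc1cc(O)cc(OCc2ccccc2)c1)OC(C)=O | intermediate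
20 | sodium 3-(benzyloxy)-5-[(S)-8-({2-[(S)-8-acetoxyundecyl]-4,6-bis(benzyloxy)benzoyl}oxy)undecyl]phenyl sulfate | CCC[C@@H](CCCCCCCc1cc(OCc2ccccc2)cc(OCc2ccccc2)c1C(=O)O[C@@H](CCC)CCCCCCCc1cc(OCc2ccccc2)cc(OS(=O)(=O)[O-])c1)OC(C)=O.[Na+] | intermediate
21 | Integracin D | CCC[C@@H](CCCCCCCc1cc(O)cc(O)c1C(=O)O[C@@H](CCC)CCCCCCCc1cc(O)cc(OS(=O)(=O)O)c1)OC(C)=O | target

**Summary**
Total step count: 11. Longest linear sequence: 9 steps (1, 2, 3, 5, 6, 7, 9, 10, 11). Compound 7 is used twice, in steps 3 and 7, so both (S) centres come from step 2.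

Steps most likely to fail:

Step 2 (lithiation–borylation). The risks are a sluggish 1,2-shift of the carbamate-bearing boronate and erosion of er. The fallback sets out from 1 and returns to the route at 7. Compound 1 is acylated with 2,4,6-triisopropylbenzoyl chloride (pyridine, DMAP) to oct-7-en-1-yl 2,4,6-triisopropylbenzoate F1. Treatment with s-BuLi/(−)-sparteine in Et2O at −78 °C and then Me3SnCl gives the storable (S)-1-(trimethylstannyl)oct-7-en-1-yl 2,4,6-triisopropylbenzoate F2, whose er can be measured before use. Tin–lithium exchange with n-BuLi at −78 °C regenerates, with retention and free of diamine, (S)-1-lithiooct-7-en-1-yl 2,4,6-triisopropylbenzoate F3, the same species that was trapped by tin. F3 adds to 3 to give the lithium boronate complex F4. Because the benzoate is the better leaving group, the 1,2-shift runs on warming to rt without a Lewis acid and gives 6, which is oxidised as in step 2 to 7.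

Step 7 (esterification of a di-ortho-substituted benzoic acid with a secondary alcohol). The risk is slow acyl transfer to the hindered carbonyl. The fallback sets out from 7 and returns at 15; it activates the alcohol instead of the acid. Mitsunobu inversion of 7 with 4-nitrobenzoic acid (PPh3, DIAD, THF) gives (R)-undec-10-en-4-yl 4-nitrobenzoate F5. LiOH in THF/H2O then gives (R)-undec-10-en-4-ol F6. A second Mitsunobu reaction of F6 with acid 13 (PPh3, DIAD, toluene) lets the carboxylate attack the activated carbinol carbon by SN2, so the hindrance at the acyl carbon does not matter, and the inversion delivers the (S) ester 15.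

Step 9 (B-alkyl Suzuki coupling with a free bromophenol next to base-sensitive esters). The risks are slow oxidative addition of the phenoxide and acetate hydrolysis on prolonged heating. The fallback sets out from 17 and returns at 20. Compound 17 is sulfated first (SO3·pyridine, pyridine; then NaHCO3) to sodium 3-(benzyloxy)-5-bromophenyl sulfate F7. F7 is coupled with borane 18 (Pd(OAc)2, SPhos, K3PO4, THF/DMF/H2O, 40 °C). The aryl bromide is then no longer a phenoxide, the coupling gives 20 directly, and step 10 is no longer needed.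

**Further compounds**
F1 | step 2 | oct-7-en-1-yl 2,4,6-triisopropylbenzoate | C=CCCCCCCOC(=O)c1c(C(C)C)cc(C(C)C)cc1C(C)C
F2 | step 2 | (S)-1-(trimethylstannyl)oct-7-en-1-yl 2,4,6-triisopropylbenzoate | C[Sn](C)(C)[C@@H](CCCCCC=C)OC(=O)c1c(C(C)C)cc(C(C)C)cc1C(C)C
F3 | step 2 | (S)-1-lithiooct-7-en-1-yl 2,4,6-triisopropylbenzoate | [Li][C@@H](CCCCCC=C)OC(=O)c1c(C(C)C)cc(C(C)C)cc1C(C)C
F4 | step 2 | lithium (S)-boronate complex formed from F3 and 3 | CCC[B-]1(OC(C)(C)C(C)(C)O1)[C@@H](CCCCCC=C)OC(=O)c1c(C(C)C)cc(C(C)C)cc1C(C)C.[Li+]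
F5 | step 7 | (R)-undec-10-en-4-yl 4-nitrobenzoate | CCC[C@H](CCCCCC=C)OC(=O)c1ccc(cc1)[N+](=O)[O-]
F6 | step 7 | (R)-undec-10-en-4-ol | CCC[C@H](CCCCCC=C)O
F7 | step 9 | sodium 3-(benzyloxy)-5-bromophenyl sulfate | [Na+].[O-]S(=O)(=O)Oc1cc(Br)cc(OCc2ccccc2)c1
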